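The eleven-membered carbocycle is numbered C1 (bears CO2H), C1=C2, C5 (methylidene), C6 (OH), C8 (gem-dimethyl), C10 (isovalerate). Everything rests on disconnecting it at C5–C6, the 2-methylidene carbinol C5(=CH2)–C6(OH) of the cycloundecene ring. One ligand-controlled intramolecular Nozaki–Hiyama–Kishi reaction of an open-chain 2-iodo-1-alkene aldehyde closes the ring, creates the exocyclic methylene/allylic alcohol array and sets C6. The precursor 16 already holds the (E)-enoate (ring-cis C1=C2), the C10 ester and the gem-dimethyl turn. It is built linearly from 3,3-dimethylpentane-1,5-diol by chromium-catalysed asymmetric 2-bromoallylation, carbonylation and cross-metathesis with 2-iodohexa-1,5-diene.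

Key step: step 10

Remark: the chiral chromium ligand (a 2-(2-sulfonamidoaryl)-4-alkyloxazoline) is used in the antipode that directs Re-face addition in steps 3 and 10, to be confirmed on aldehyde 4; species bound only to a catalyst are not numbered, stoichiometric intermediates are.

Step 1
Reactants: 1 3,3-dimethylpentane-1,5-diol
Product: 3 5-[(tert-butyldimethylsilyl)oxy]-3,3-dimethylpentan-1-ol, via sodium monoalkoxide 2 (not isolated)
Conditions: NaH (1.0 equiv), THF, 0 °C to rt; TBSCl (1.0 equiv)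
Reagents that add atoms: sodium hydride, [Na+].[H-] (sodium in 2 only); tert-butyldimethylsilyl chloride, CC(C)(C)[Si](C)(C)Cl
Why: O-silylation of the sparingly soluble mono-sodium alkoxide of a symmetric diol should give mainly the mono-ether, and the two ends are equivalent, so no regiochemistry arises.

Step 2
Reactants: 3 5-[(tert-butyldimethylsilyl)oxy]-3,3-dimethylpentan-1-ol
Product: 4 5-[(tert-butyldimethylsilyl)oxy]-3,3-dimethylpentanal
Conditions: TEMPO (10 mol%), PhI(OAc)2 (1.1 equiv), CH2Cl2, rt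
Reagents that add atoms: none
Why: TEMPO-catalysed oxoammonium oxidation should stop at the aldehyde and leave the silyl ether intact.

Step 3
Reactants: 4 5-[(tert-butyldimethylsilyl)oxy]-3,3-dimethylpentanal; 5 2,3-dibromoprop-1-ene
Product: 7 (4S)-2-bromo-8-[(tert-butyldimethylsilyl)oxy]-6,6-dimethyloct-1-en-4-ol, via trimethylsilyl ether 6 (not isolated)
Conditions: CrCl2 (10 mol%), chiral 2-(2-sulfonamidoaryl)oxazoline ligand (11 mol%), Et3N (20 mol%), cobalt phthalocyanine (1 mol%), Mn (2 equiv), TMSCl (2 equiv), THF, 0 °C to rt; then K2CO3 (cat.), MeOH, 0 °C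
Reagents that add atoms: chlorotrimethylsilane, C[Si](C)(C)Cl (in 6 only)
Why: In this catalytic asymmetric Nozaki–Hiyama 2-haloallylation only the allylic C–Br bond is reduced (Co/Cr), the ligand-bearing 2-bromoallylchromium(III) should add to the Re face of 4 to set (4S), the future C10, Mn/TMSCl turn the chromium over, and the vinylic bromide is inert without nickel.

Step 4
Reactants: 7 (4S)-2-bromo-8-[(tert-butyldimethylsilyl)oxy]-6,6-dimethyloct-1-en-4-ol; 8 3-methylbutanoyl chloride
Product: 9 (4S)-2-bromo-8-[(tert-butyldimethylsilyl)oxy]-6,6-dimethyloct-1-en-4-yl 3-methylbutanoate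
Conditions: pyridine, DMAP (cat.), CH2Cl2, 0 °C to rt
Reagents that add atoms: none
Why: DMAP-catalysed acylation installs the isovalerate of the target with retention, because the carbinol C–O bond is not touched.

Step 5
Reactants: 9 (4S)-2-bromo-8-[(tert-butyldimethylsilyl)oxy]-6,6-dimethyloct-1-en-4-yl 3-methylbutanoate
Product: 10 2-(trimethylsilyl)ethyl (4S)-8-[(tert-butyldimethylsilyl)oxy]-6,6-dimethyl-2-methylidene-4-[(3-methylbutanoyl)oxy]octanoate
Conditions: Pd(OAc)2 (5 mol%), Xantphos (6 mol%), CO (1 atm), Me3SiCH2CH2OH (3 equiv), Et3N (2 equiv), toluene, 80 °C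
Reagents that add atoms: carbon monoxide, [C-]#[O+]; 2-(trimethylsilyl)ethanol, C[Si](C)(C)CCO
Why: Pd-catalysed alkoxycarbonylation of the alkenyl bromide (oxidative addition, CO insertion, alcoholysis) should give the 2-substituted acrylate as a fluoride-labile ester without touching the stereocentre, the isovalerate or the silyl ether.

Step 6
Reactants: 11 hex-1-en-5-yne
Product: 13 2-iodohexa-1,5-diene, via alkenylborane 12 (not isolated)
Conditions: B-iodo-9-BBN (1.05 equiv), pentane, −20 to 0 °C; AcOH, 0 °C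
Reagents that add atoms: 9-iodo-9-borabicyclo[3.3.1]nonane, IB1C2CCCC1CCC2
Why: Haloboration–protodeboronation adds B–I syn to the terminal alkyne only (iodine to the internal carbon) and acetic acid cleaves the C–B bond, a net Markovnikov hydroiodination that leaves the alkene untouched.

Step 7
Reactants: 10 2-(trimethylsilyl)ethyl (4S)-8-[(tert-butyldimethylsilyl)oxy]-6,6-dimethyl-2-methylidene-4-[(3-methylbutanoyl)oxy]octanoate; 13 2-iodohexa-1,5-diene (3 equiv)
Product: 14 2-(trimethylsilyl)ethyl (2E)-2-{(2S)-6-[(tert-butyldimethylsilyl)oxy]-4,4-dimethyl-2-[(3-methylbutanoyl)oxy]hexyl}-6-iodohepta-2,6-dienoate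
Conditions: (H2IMes)Cl2Ru(=CH-2-iPrOC6H4) (2 × 5 mol%), CH2Cl2, 40 °C
Reagents that add atoms: none
Why: Olefin cross-metathesis of a terminal olefin with a 1,1-disubstituted acrylate should give the trisubstituted enoate, (E) being favoured because the C3 chain lies trans to the ester, while the 2-iodo-1-alkene is too hindered and electron-poor to enter the cycle.

Step 8
Reactants: 14 2-(trimethylsilyl)ethyl (2E)-2-{(2S)-6-[(tert-butyldimethylsilyl)oxy]-4,4-dimethyl-2-[(3-methylbutanoyl)oxy]hexyl}-6-iodohepta-2,6-dienoate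
Product: 15 2-(trimethylsilyl)ethyl (2E)-2-{(2S)-6-hydroxy-4,4-dimethyl-2-[(3-methylbutanoyl)oxy]hexyl}-6-iodohepta-2,6-dienoate
Conditions: CSA (0.2 equiv), MeOH/CH2Cl2 (1:1), 0 °C
Reagents that add atoms: none
Why: Acid-catalysed methanolysis removes the primary TBS ether, and both esters and the alkenyl iodide should tolerate catalytic acid at 0 °C.

Step 9
Reactants: 15 2-(trimethylsilyl)ethyl (2E)-2-{(2S)-6-hydroxy-4,4-dimethyl-2-[(3-methylbutanoyl)oxy]hexyl}-6-iodohepta-2,6-dienoate
Product: 16 2-(trimethylsilyl)ethyl (2E)-2-{(2S)-4,4-dimethyl-2-[(3-methylbutanoyl)oxy]-6-oxohexyl}-6-iodohepta-2,6-dienoate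
Conditions: TEMPO (10 mol%), PhI(OAc)2 (1.1 equiv), CH2Cl2, rt
Reagents that add atoms: none
Why: TEMPO-catalysed oxoammonium oxidation gives the aldehyde under neutral conditions compatible with the alkenyl iodide and both esters.

Step 10
Reactants: 16 2-(trimethylsilyl)ethyl (2E)-2-{(2S)-4,4-dimethyl-2-[(3-methylbutanoyl)oxy]-6-oxohexyl}-6-iodohepta-2,6-dienoate
Product: 19 2-(trimethylsilyl)ethyl (1E,6S,10S)-6-hydroxy-8,8-dimethyl-5-methylidene-10-[(3-methylbutanoyl)oxy]cycloundec-1-ene-1-carboxylate, via alkenylchromium(III) species 17 (not isolated), via chromium(III) alkoxide 18 (not isolated)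
Conditions: CrCl2 (4 equiv), chiral 2-(2-sulfonamidoaryl)oxazoline ligand (4.4 equiv), Et3N (4.4 equiv), NiCl2·neocuproine (10 mol%), MeCN/THF, slow addition of 16 to 2 mM, rt; aqueous sodium serinate work-up (ligand and Et3N recovered)
Reagents that add atoms: chromium(II) chloride, Cl[Cr]Cl (in 17 and 18 only)
Why: Ni(0), formed from the Ni(II) co-catalyst by Cr(II), inserts into the C5–I bond of 16 and transmetalates to Cr(III); alkenylchromium 17 adds to the C6 aldehyde to give alkoxide 18, which is hydrolysed on work-up. The closest known reaction type is the intramolecular Nozaki–Hiyama–Kishi coupling of 2-iodo-1-alkenes with aldehydes used to close medium and large 2-methylidene cycloalkanols, here in its ligand-controlled asymmetric form. The ring closes at C5–C6 in the 11-exo-trig mode. The new C6 stereocentre is controlled by the chiral sulfonamide–oxazoline ligand on Cr(III), which should deliver the alkenyl group to the Re face of the aldehyde and so give (6S); the remote C10 centre is not relied on. The step needs selectivity for the aldehyde over the two esters and the enoate, secured by the low basicity and aldehyde selectivity of organochromium(III), and cyclisation over oligomerisation, favoured by high dilution and by two built-in turns, the ring-cis C1=C2 olefin and the C8 gem-dimethyl group.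

Step 11
Reactants: 19 2-(trimethylsilyl)ethyl (1E,6S,10S)-6-hydroxy-8,8-dimethyl-5-methylidene-10-[(3-methylbutanoyl)oxy]cycloundec-1-ene-1-carboxylate
Product: 21 (1E,6S,10S)-6-hydroxy-8,8-dimethyl-5-methylidene-10-[(3-methylbutanoyl)oxy]cycloundec-1-ene-1-carboxylic acid, via tetrabutylammonium carboxylate 20 (not isolated)
Conditions: TBAF (3 equiv), THF, 0 °C to rt; then cold 0.1 M HCl to pH 3
Reagents that add atoms: tetrabutylammonium fluoride, CCCC[N+](CCCC)(CCCC)CCCC.[F-] (cation in 20 only)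
Why: Fluoride-induced fragmentation of the 2-(trimethylsilyl)ethyl ester (β-elimination to ethene and Me3SiF) frees the acid without hydrolysis, so the isovalerate, the allylic alcohol and both stereocentres should survive.

Compound list
1 | 3,3-dimethylpentane-1,5-diol | OCCC(C)(C)CCO | starting material
2 | sodium 5-hydroxy-3,3-dimethylpentan-1-olate | [Na+].[O-]CCC(C)(C)CCO | intermediate
3 | 5-[(tert-butyldimethylsilyl)oxy]-3,3-dimethylpentan-1-ol | OCCC(C)(C)CCO[Si](C)(C)C(C)(C)C | intermediate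
4 | 5-[(tert-butyldimethylsilyl)oxy]-3,3-dimethylpentanal | O=CCC(C)(C)CCO[Si](C)(C)C(C)(C)C | intermediate
5 | 2,3-dibromoprop-1-ene | C=C(Br)CBr | starting material
6 | (4S)-2-bromo-8-[(tert-butyldimethylsilyl)oxy]-6,6-dimethyl-4-[(trimethylsilyl)oxy]oct-1-ene | C=C(Br)C[C@@H](O[Si](C)(C)C)CC(C)(C)CCO[Si](C)(C)C(C)(C)C | intermediate
7 | (4S)-2-bromo-8-[(tert-butyldimethylsilyl)oxy]-6,6-dimethyloct-1-en-4-ol | C=C(Br)C[C@@H](O)CC(C)(C)CCO[Si](C)(C)C(C)(C)C | intermediate
8 | 3-methylbutanoyl chloride | CC(C)CC(=O)Cl | starting material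
9 | (4S)-2-bromo-8-[(tert-butyldimethylsilyl)oxy]-6,6-dimethyloct-1-en-4-yl 3-methylbutanoate | C=C(Br)C[C@@H](OC(=O)CC(C)C)CC(C)(C)CCO[Si](C)(C)C(C)(C)C | intermediate
10 | 2-(trimethylsilyl)ethyl (4S)-8-[(tert-butyldimethylsilyl)oxy]-6,6-dimethyl-2-methylidene-4-[(3-methylbutanoyl)oxy]octanoate | C=C(C(=O)OCC[Si](C)(C)C)C[C@@H](OC(=O)CC(C)C)CC(C)(C)CCO[Si](C)(C)C(C)(C)C | intermediate
11 | hex-1-en-5-yne | C=CCCC#C | starting material
12 | 9-[(1Z)-2-iodohexa-1,5-dien-1-yl]-9-borabicyclo[3.3.1]nonane | C=CCC/C(I)=C/B1C2CCCC1CCC2 | intermediate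
13 | 2-iodohexa-1,5-diene | C=CCCC(I)=C | intermediate
14 | 2-(trimethylsilyl)ethyl (2E)-2-{(2S)-6-[(tert-butyldimethylsilyl)oxy]-4,4-dimethyl-2-[(3-methylbutanoyl)oxy]hexyl}-6-iodohepta-2,6-dienoate | C=C(I)CC/C=C(/C(=O)OCC[Si](C)(C)C)C[C@@H](OC(=O)CC(C)C)CC(C)(C)CCO[Si](C)(C)C(C)(C)C | intermediate
15 | 2-(trimethylsilyl)ethyl (2E)-2-{(2S)-6-hydroxy-4,4-dimethyl-2-[(3-methylbutanoyl)oxy]hexyl}-6-iodohepta-2,6-dienoate | C=C(I)CC/C=C(/C(=O)OCC[Si](C)(C)C)C[C@@H](OC(=O)CC(C)C)CC(C)(C)CCO | intermediate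
16 | 2-(trimethylsilyl)ethyl (2E)-2-{(2S)-4,4-dimethyl-2-[(3-methylbutanoyl)oxy]-6-oxohexyl}-6-iodohepta-2,6-dienoate | C=C(I)CC/C=C(/C(=O)OCC[Si](C)(C)C)C[C@@H](OC(=O)CC(C)C)CC(C)(C)CC=O | intermediate
17 | alkenylchromium(III) dichloride from 16 (C–I replaced by C–CrCl2; carries the chiral ligand in the flask) | C=C([Cr](Cl)Cl)CC/C=C(/C(=O)OCC[Si](C)(C)C)C[C@@H](OC(=O)CC(C)C)CC(C)(C)CC=O | intermediate
18 | chromium(III) alkoxide of 19 | C=C1CC/C=C(/C(=O)OCC[Si](C)(C)C)C[C@@H](OC(=O)CC(C)C)CC(C)(C)C[C@@H]1O[Cr](Cl)Cl | intermediate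
19 | 2-(trimethylsilyl)ethyl (1E,6S,10S)-6-hydroxy-8,8-dimethyl-5-methylidene-10-[(3-methylbutanoyl)oxy]cycloundec-1-ene-1-carboxylate | C=C1CC/C=C(/C(=O)OCC[Si](C)(C)C)C[C@@H](OC(=O)CC(C)C)CC(C)(C)C[C@@H]1O | intermediate
20 | tetrabutylammonium (1E,6S,10S)-6-hydroxy-8,8-dimethyl-5-methylidene-10-[(3-methylbutanoyl)oxy]cycloundec-1-ene-1-carboxylate | C=C1CC/C=C(/C(=O)[O-])C[C@@H](OC(=O)CC(C)C)CC(C)(C)C[C@@H]1O.CCCC[N+](CCCC)(CCCC)CCCC | intermediate
21 | (1E,6S,10S)-6-hydroxy-8,8-dimethyl-5-methylidene-10-[(3-methylbutanoyl)oxy]cycloundec-1-ene-1-carboxylic acid | C=C1CC/C=C(/C(=O)O)C[C@@H](OC(=O)CC(C)C)CC(C)(C)C[C@@H]1O | target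

Total step count: 11. Longest linear sequence: 10 (steps 1–5 and 7–11; step 6 prepares the metathesis partner).

Steps most likely to fail

Step 10 (ring closure). The facial selectivity at C6 may be poor or reversed, because the conformation of the closing eleven-membered ring can override the ligand, and intermolecular coupling may compete. Fallback: the closure is kept and C6 is set afterwards by redox. It sets out from 19 (any C6 epimer ratio): Dess–Martin periodinane (NaHCO3, CH2Cl2, 0 °C) should give the cross-conjugated macrocyclic enone 2-(trimethylsilyl)ethyl (1E,10S)-8,8-dimethyl-5-methylidene-10-[(3-methylbutanoyl)oxy]-6-oxocycloundec-1-ene-1-carboxylate F1. Corey–Bakshi–Shibata reduction ((R)-Me-CBS cat., catecholborane, toluene, −78 °C; alkenyl branch as the large group) should then give, through the O-catecholboryl ether F2 and aqueous work-up, the (6S)-alcohol, coming back at 19.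

Step 7 (cross-metathesis). The hindered, electron-poor 1,1-disubstituted acrylate may react too slowly while 13 homodimerises, and geometric purity may erode. Fallback: the order of the two C–C bond formations is exchanged so that the metathesis becomes intramolecular. It sets out from 10: CSA/MeOH should give the primary alcohol F3 and TEMPO/PhI(OAc)2 the aldehyde F4. Ni/Cr coupling with 13 under the ligand-controlled conditions of step 10 (through hexa-1,5-dien-2-ylchromium(III) dichloride F5 and the chromium alkoxide F6) should give the tetraene allylic alcohol F7. Ring-closing metathesis of its terminal vinyl group onto the acrylate (same Ru catalyst, toluene, 1 mM, 80 °C) closes C1=C2 and comes back at 19.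

Step 3 (asymmetric 2-bromoallylation). Enantiofacial discrimination at the α-unbranched, β-quaternary aldehyde may be insufficient. Fallback: C10 is set by asymmetric propargylation instead. It sets out from 4: allenylboronic acid pinacol ester under chiral BINOL-phosphoric acid catalysis (toluene, 4 Å MS, 0 °C; antipode for Re-face attack) should give, through the O-boryl adduct F8, the homopropargylic alcohol F9. Acylation with 8 (pyridine, DMAP) gives the ester F10. Pd-catalysed branched-selective hydroalkoxycarbonylation of the terminal alkyne (Pd(OAc)2, 2-pyridyldiphenylphosphine, MsOH cat., CO, Me3SiCH2CH2OH, 50 °C) comes back at 10.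

Further compounds
F1 | step 10 | 2-(trimethylsilyl)ethyl (1E,10S)-8,8-dimethyl-5-methylidene-10-[(3-methylbutanoyl)oxy]-6-oxocycloundec-1-ene-1-carboxylate | C=C1CC/C=C(/C(=O)OCC[Si](C)(C)C)C[C@@H](OC(=O)CC(C)C)CC(C)(C)CC1=O
F2 | step 10 | O-(1,3,2-benzodioxaborol-2-yl) ether of 19 | C=C1CC/C=C(/C(=O)OCC[Si](C)(C)C)C[C@@H](OC(=O)CC(C)C)CC(C)(C)C[C@@H]1OB2Oc3ccccc3O2
F3 | step 7 | 2-(trimethylsilyl)ethyl (4S)-8-hydroxy-6,6-dimethyl-2-methylidene-4-[(3-methylbutanoyl)oxy]octanoate | C=C(C(=O)OCC[Si](C)(C)C)C[C@@H](OC(=O)CC(C)C)CC(C)(C)CCO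
F4 | step 7 | 2-(trimethylsilyl)ethyl (4S)-6,6-dimethyl-2-methylidene-4-[(3-methylbutanoyl)oxy]-8-oxooctanoate | C=C(C(=O)OCC[Si](C)(C)C)C[C@@H](OC(=O)CC(C)C)CC(C)(C)CC=O
F5 | step 7 | hexa-1,5-dien-2-ylchromium(III) dichloride | C=CCCC(=C)[Cr](Cl)Cl
F6 | step 7 | chromium(III) alkoxide of F7 | C=CCCC(=C)[C@@H](O[Cr](Cl)Cl)CC(C)(C)C[C@H](OC(=O)CC(C)C)CC(=C)C(=O)OCC[Si](C)(C)C
F7 | step 7 | 2-(trimethylsilyl)ethyl (4S,8S)-8-hydroxy-6,6-dimethyl-2,9-dimethylidene-4-[(3-methylbutanoyl)oxy]tridec-12-enoate | C=CCCC(=C)[C@@H](O)CC(C)(C)C[C@H](OC(=O)CC(C)C)CC(=C)C(=O)OCC[Si](C)(C)C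
F8 | step 3 | 2-{[(4S)-8-[(tert-butyldimethylsilyl)oxy]-6,6-dimethyloct-1-yn-4-yl]oxy}-4,4,5,5-tetramethyl-1,3,2-dioxaborolane | C#CC[C@@H](OB1OC(C)(C)C(C)(C)O1)CC(C)(C)CCO[Si](C)(C)C(C)(C)C
F9 | step 3 | (4S)-8-[(tert-butyldimethylsilyl)oxy]-6,6-dimethyloct-1-yn-4-ol | C#CC[C@@H](O)CC(C)(C)CCO[Si](C)(C)C(C)(C)C
F10 | step 3 | (4S)-8-[(tert-butyldimethylsilyl)oxy]-6,6-dimethyloct-1-yn-4-yl 3-methylbutanoate | C#CC[C@@H](OC(=O)CC(C)C)CC(C)(C)CCO[Si](C)(C)C(C)(C)C
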